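**Retrosynthetic overview**
1. Rings: A = 4-hydroxy-3-aryloxyphenyl, B = 1,3-phenylene, C = 3,4-dihydroxy-5-aryloxyphenyl, D = 1,4-phenylene; all four are bought as benzene building blocks.
2. Target 25 ⇐ protected macrocyclic stilbene 24: one hydrogenation saturates the A–D alkene and removes the benzyl ether (ring A) and the diphenylmethylene ketal (ring C).
3. 24 ⇐ dialdehyde 23 by McMurry macrocyclization at the A–D bridge; this 19-membered ring is the only ring formed and it is formed last.
4. 23 ⇐ Wittig union at the B–C bridge of AB phosphonium salt 11 and CD aldehyde 19, then alkene saturation and acetal hydrolysis.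
5. 11 ⇐ 3,4-dihydroxybenzaldehyde + 3-(hydroxymethyl)phenylboronic acid (Chan–Lam ether); 19 ⇐ methyl gallate + 4-fluorobenzaldehyde (SNAr ether).

Assumption: the target has no stereocentre and no fixed stereogenic element (flexible, achiral macrocycle), so no stereocontrol is needed and the SMILES is taken as drawn.

**Route**

Step 1
Reactants: 1 3,4-dihydroxybenzaldehyde; 2 benzyl bromide
Product: 3 4-(benzyloxy)-3-hydroxybenzaldehyde
Conditions: BnBr (1.05 equiv), NaHCO3, NaI (cat.), DMF, 40 °C
Reagents that add atoms: benzyl bromide, BrCc1ccccc1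
Why: Williamson etherification under weak base, where only the more acidic 4-OH (para to the formyl group) is ionized by NaHCO3, so mono-benzylation is regioselective.

Step 2
Reactants: 3 4-(benzyloxy)-3-hydroxybenzaldehyde; 4 ethylene glycol
Product: 5 2-(benzyloxy)-5-(1,3-dioxolan-2-yl)phenol
Conditions: ethylene glycol, p-TsOH (cat.), toluene, reflux, Dean–Stark
Reagents that add atoms: ethylene glycol, OCCO
Why: Acid-catalysed acetalization with azeotropic water removal masks the ring A aldehyde until the macrocyclization, while phenol and benzyl ether are inert.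

Step 3
Reactants: 5 2-(benzyloxy)-5-(1,3-dioxolan-2-yl)phenol; 6 [3-(hydroxymethyl)phenyl]boronic acid
Product: 7 {3-[2-(benzyloxy)-5-(1,3-dioxolan-2-yl)phenoxy]phenyl}methanol
Conditions: Cu(OAc)2 (1 equiv), pyridine, 4 Å molecular sieves, CH2Cl2, air, rt
Reagents that add atoms: [3-(hydroxymethyl)phenyl]boronic acid, OCc1cccc(B(O)O)c1
Why: Chan–Lam oxidative O-arylation at room temperature forms the A–O–B diaryl ether without touching the acetal, the phenol reacting far faster than the benzylic alcohol.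

Step 4
Reactants: 7 {3-[2-(benzyloxy)-5-(1,3-dioxolan-2-yl)phenoxy]phenyl}methanol; 8 carbon tetrabromide; 9 triphenylphosphine
Product: 10 2-{4-(benzyloxy)-3-[3-(bromomethyl)phenoxy]phenyl}-1,3-dioxolane
Conditions: CBr4, PPh3, CH2Cl2, 0 °C to rt
Reagents that add atoms: carbon tetrabromide, BrC(Br)(Br)Br
Why: Appel reaction converts the primary benzylic alcohol into the bromide under essentially neutral conditions that spare the dioxolane.

Step 5
Reactants: 10 2-{4-(benzyloxy)-3-[3-(bromomethyl)phenoxy]phenyl}-1,3-dioxolane; 9 triphenylphosphine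
Product: 11 {3-[2-(benzyloxy)-5-(1,3-dioxolan-2-yl)phenoxy]benzyl}triphenylphosphonium bromide
Conditions: PPh3, toluene, 90 °C
Reagents that add atoms: triphenylphosphine, c1ccc(cc1)P(c1ccccc1)c1ccccc1
Why: SN2 quaternization of the benzylic bromide by the phosphine gives the Wittig salt, which precipitates from toluene.

Step 6
Reactants: 12 methyl gallate; 13 dichlorodiphenylmethane
Product: 14 methyl 7-hydroxy-2,2-diphenyl-1,3-benzodioxole-5-carboxylate
Conditions: Ph2CCl2 (1.2 equiv), neat, 180 °C, 15 min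
Reagents that add atoms: dichlorodiphenylmethane, ClC(Cl)(c1ccccc1)c1ccccc1
Why: Ketalization of a vicinal diol with the gem-dichloride can only bridge two adjacent hydroxyls, so the 3,4-catechol is protected and the 5-OH stays free.

Step 7
Reactants: 14 methyl 7-hydroxy-2,2-diphenyl-1,3-benzodioxole-5-carboxylate; 15 4-fluorobenzaldehyde
Product: 16 methyl 7-(4-formylphenoxy)-2,2-diphenyl-1,3-benzodioxole-5-carboxylate
Conditions: K2CO3, DMF, 120 °C
Reagents that add atoms: 4-fluorobenzaldehyde, O=Cc1ccc(F)cc1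
Why: SNAr displacement of fluoride activated by the para-formyl group forms the C–O–D diaryl ether with an ester and an aldehyde that are already differentiated.

Step 8
Reactants: 16 methyl 7-(4-formylphenoxy)-2,2-diphenyl-1,3-benzodioxole-5-carboxylate; 4 ethylene glycol
Product: 17 methyl 7-[4-(1,3-dioxolan-2-yl)phenoxy]-2,2-diphenyl-1,3-benzodioxole-5-carboxylate
Conditions: ethylene glycol, PPTS (cat.), toluene, reflux, Dean–Stark
Reagents that add atoms: ethylene glycol, OCCO
Why: Mild PPTS-catalysed acetalization masks the ring D aldehyde while the diphenylmethylene ketal and the ester survive.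

Step 9
Reactants: 17 methyl 7-[4-(1,3-dioxolan-2-yl)phenoxy]-2,2-diphenyl-1,3-benzodioxole-5-carboxylate
Product: 18 {7-[4-(1,3-dioxolan-2-yl)phenoxy]-2,2-diphenyl-1,3-benzodioxol-5-yl}methanol
Conditions: LiAlH4, THF, 0 °C; aqueous NaOH work-up
Reagents that add atoms: none
Why: Hydride reduction takes the ester to the benzylic alcohol, and acetal, ketal and diaryl ether are inert to LiAlH4.

Step 10
Reactants: 18 {7-[4-(1,3-dioxolan-2-yl)phenoxy]-2,2-diphenyl-1,3-benzodioxol-5-yl}methanol
Product: 19 7-[4-(1,3-dioxolan-2-yl)phenoxy]-2,2-diphenyl-1,3-benzodioxole-5-carbaldehyde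
Conditions: activated MnO2 (excess), CH2Cl2, rt
Reagents that add atoms: none
Why: Benzylic alcohol oxidation by MnO2 is neutral and stops cleanly at the aldehyde.

Step 11
Reactants: 11 {3-[2-(benzyloxy)-5-(1,3-dioxolan-2-yl)phenoxy]benzyl}triphenylphosphonium bromide; 19 7-[4-(1,3-dioxolan-2-yl)phenoxy]-2,2-diphenyl-1,3-benzodioxole-5-carbaldehyde
Product: 21 6-(2-{3-[2-(benzyloxy)-5-(1,3-dioxolan-2-yl)phenoxy]phenyl}ethenyl)-4-[4-(1,3-dioxolan-2-yl)phenoxy]-2,2-diphenyl-1,3-benzodioxole (E/Z mixture), via phosphonium ylide 20 (not isolated)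
Conditions: KOtBu, THF, 0 °C; then 19, 0 °C to rt
Reagents that add atoms: none
Why: Wittig olefination of the semi-stabilized benzylic ylide with the ring C aldehyde builds the B–C two-carbon bridge, and the alkene geometry is irrelevant because the bond is saturated in the next step.

Step 12
Reactants: 21 stilbene bis-dioxolane (E/Z mixture)
Product: 22 6-(2-{3-[2-(benzyloxy)-5-(1,3-dioxolan-2-yl)phenoxy]phenyl}ethyl)-4-[4-(1,3-dioxolan-2-yl)phenoxy]-2,2-diphenyl-1,3-benzodioxole
Conditions: H2 (1 atm), 10% Pd/C, Ph2S (0.01 equiv), EtOAc, rt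
Reagents that add atoms: none
Why: Chemoselective heterogeneous hydrogenation on sulfide-poisoned palladium saturates the stilbene while hydrogenolysis of the benzyl ether and the diphenylmethylene ketal is suppressed, giving a flexible bibenzyl for ring closure.

Step 13
Reactants: 22 bibenzyl bis-dioxolane
Product: 23 4-(benzyloxy)-3-(3-{2-[7-(4-formylphenoxy)-2,2-diphenyl-1,3-benzodioxol-5-yl]ethyl}phenoxy)benzaldehyde
Conditions: 1 M HCl, THF, rt
Reagents that add atoms: water, O
Why: Dilute-acid acetal hydrolysis frees both aryl aldehydes, while the far more robust diphenylmethylene ketal and the benzyl ether remain.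

Step 14
Reactants: 23 dialdehyde
Product: 24 protected macrocyclic stilbene (19-membered ring; ring A O-benzyl, ring C 3,4-O-diphenylmethylene, CH=CH between rings A and D; E/Z mixture)
Conditions: TiCl3(DME)1.5, Zn(Cu) couple, DME, reflux; 23 added by syringe pump over 30 h (final 2 mM)
Reagents that add atoms: none
Why: Intramolecular McMurry reductive carbonyl coupling under pseudo-high dilution on low-valent titanium closes the 19-membered ring at the A–D bridge, and the alkene geometry is irrelevant.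

Step 15
Reactants: 24 protected macrocyclic stilbene
Product: 25 target macrocyclic bis(bibenzyl) triol
Conditions: H2 (3 atm), 20% Pd(OH)2/C, EtOAc/MeOH 1:1, rt
Reagents that add atoms: none
Why: One catalytic hydrogenation saturates the stilbene and hydrogenolyses the benzyl ether and the diphenylmethylene ketal, releasing the three phenols; no stereocentre is created.

**Compound list**
1 | 3,4-dihydroxybenzaldehyde | O=Cc1ccc(O)c(O)c1 | starting material
2 | benzyl bromide | BrCc1ccccc1 | starting material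
3 | 4-(benzyloxy)-3-hydroxybenzaldehyde | O=Cc1ccc(OCc2ccccc2)c(O)c1 | intermediate
4 | ethylene glycol | OCCO | starting material
5 | 2-(benzyloxy)-5-(1,3-dioxolan-2-yl)phenol | Oc1cc(C2OCCO2)ccc1OCc1ccccc1 | intermediate
6 | [3-(hydroxymethyl)phenyl]boronic acid | OCc1cccc(B(O)O)c1 | starting material
7 | {3-[2-(benzyloxy)-5-(1,3-dioxolan-2-yl)phenoxy]phenyl}methanol | OCc1cccc(Oc2cc(C3OCCO3)ccc2OCc2ccccc2)c1 | intermediate
8 | carbon tetrabromide | BrC(Br)(Br)Br | starting material
9 | triphenylphosphine | c1ccc(cc1)P(c1ccccc1)c1ccccc1 | starting material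
10 | 2-{4-(benzyloxy)-3-[3-(bromomethyl)phenoxy]phenyl}-1,3-dioxolane | BrCc1cccc(Oc2cc(C3OCCO3)ccc2OCc2ccccc2)c1 | intermediate
11 | {3-[2-(benzyloxy)-5-(1,3-dioxolan-2-yl)phenoxy]benzyl}triphenylphosphonium bromide | [Br-].c1ccc(cc1)[P+](Cc1cccc(Oc2cc(C3OCCO3)ccc2OCc2ccccc2)c1)(c1ccccc1)c1ccccc1 | intermediate
12 | methyl gallate (methyl 3,4,5-trihydroxybenzoate) | COC(=O)c1cc(O)c(O)c(O)c1 | starting material
13 | dichlorodiphenylmethane | ClC(Cl)(c1ccccc1)c1ccccc1 | starting material
14 | methyl 7-hydroxy-2,2-diphenyl-1,3-benzodioxole-5-carboxylate | COC(=O)c1cc(O)c2OC(c3ccccc3)(c3ccccc3)Oc2c1 | intermediate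
15 | 4-fluorobenzaldehyde | O=Cc1ccc(F)cc1 | starting material
16 | methyl 7-(4-formylphenoxy)-2,2-diphenyl-1,3-benzodioxole-5-carboxylate | COC(=O)c1cc(Oc2ccc(C=O)cc2)c2OC(c3ccccc3)(c3ccccc3)Oc2c1 | intermediate
17 | methyl 7-[4-(1,3-dioxolan-2-yl)phenoxy]-2,2-diphenyl-1,3-benzodioxole-5-carboxylate | COC(=O)c1cc(Oc2ccc(cc2)C2OCCO2)c2OC(c3ccccc3)(c3ccccc3)Oc2c1 | intermediate
18 | {7-[4-(1,3-dioxolan-2-yl)phenoxy]-2,2-diphenyl-1,3-benzodioxol-5-yl}methanol | OCc1cc(Oc2ccc(cc2)C2OCCO2)c2OC(c3ccccc3)(c3ccccc3)Oc2c1 | intermediate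
19 | 7-[4-(1,3-dioxolan-2-yl)phenoxy]-2,2-diphenyl-1,3-benzodioxole-5-carbaldehyde | O=Cc1cc(Oc2ccc(cc2)C2OCCO2)c2OC(c3ccccc3)(c3ccccc3)Oc2c1 | intermediate
20 | {3-[2-(benzyloxy)-5-(1,3-dioxolan-2-yl)phenoxy]benzylidene}triphenylphosphorane (ylide, not isolated) | c1ccc(cc1)P(=Cc1cccc(Oc2cc(C3OCCO3)ccc2OCc2ccccc2)c1)(c1ccccc1)c1ccccc1 | intermediate
21 | 6-(2-{3-[2-(benzyloxy)-5-(1,3-dioxolan-2-yl)phenoxy]phenyl}ethenyl)-4-[4-(1,3-dioxolan-2-yl)phenoxy]-2,2-diphenyl-1,3-benzodioxole (E/Z mixture, geometry not specified) | C(=Cc1cc(Oc2ccc(cc2)C2OCCO2)c2OC(c3ccccc3)(c3ccccc3)Oc2c1)c1cccc(Oc2cc(C3OCCO3)ccc2OCc2ccccc2)c1 | intermediate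
22 | 6-(2-{3-[2-(benzyloxy)-5-(1,3-dioxolan-2-yl)phenoxy]phenyl}ethyl)-4-[4-(1,3-dioxolan-2-yl)phenoxy]-2,2-diphenyl-1,3-benzodioxole | C(Cc1cc(Oc2ccc(cc2)C2OCCO2)c2OC(c3ccccc3)(c3ccccc3)Oc2c1)c1cccc(Oc2cc(C3OCCO3)ccc2OCc2ccccc2)c1 | intermediate
23 | 4-(benzyloxy)-3-(3-{2-[7-(4-formylphenoxy)-2,2-diphenyl-1,3-benzodioxol-5-yl]ethyl}phenoxy)benzaldehyde | C(Cc1cc(Oc2ccc(C=O)cc2)c2OC(c3ccccc3)(c3ccccc3)Oc2c1)c1cccc(Oc2cc(C=O)ccc2OCc2ccccc2)c1 | intermediate
24 | protected macrocyclic stilbene: target skeleton with ring A O-benzyl, ring C 3,4-O-diphenylmethylene and CH=CH between rings A and D (E/Z mixture, geometry not specified) | C1=Cc2ccc(OCc3ccccc3)c(c2)Oc2cccc(c2)CCc2cc3OC(c4ccccc4)(c4ccccc4)Oc3c(c2)Oc2ccc1cc2 | intermediate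
25 | target macrocyclic bis(bibenzyl) triol (achiral) | Oc1ccc2cc1Oc1cccc(c1)CCc1cc(O)c(O)c(c1)Oc1ccc(cc1)CC2 | target

**Step count**
Total: 15 steps. Longest linear sequence: 10 steps (steps 1–5, then 11–15; steps 6–10, then 11–15 is equally long).

**Three steps most likely to fail, with fallbacks**

Step 14 (McMurry macrocyclization; oligomerization or pinacol formation may compete with closure of the 19-membered ring). The fallback sets out from dialdehyde 23 and switches to ring-closing metathesis. Compound 23 is treated with methylenetriphenylphosphorane F1, made in the flask from MePPh3Br and KOtBu in THF at 0 °C, to give the bis-styrene F2. F2 is then cyclized with the second-generation Grubbs catalyst (C46H65Cl2N2PRu, 5 mol %) in toluene at 1 mM and 80 °C with loss of ethylene. The fallback comes back to the route at macrocyclic stilbene 24.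

Step 3 (Chan–Lam coupling; the ortho-alkoxy phenol may arylate sluggishly and the boronic acid may homocouple or be oxidized). The fallback sets out from phenol 5 and uses an Ullmann-type coupling with methyl 3-bromobenzoate (COC(=O)c1cccc(Br)c1) under CuI, N,N-dimethylglycine hydrochloride, Cs2CO3, dioxane, 90 °C. This gives methyl 3-[2-(benzyloxy)-5-(1,3-dioxolan-2-yl)phenoxy]benzoate F3, which is reduced with LiAlH4 in THF at 0 °C. The fallback comes back to the route at alcohol 7.

Step 12 (chemoselective hydrogenation; partial loss of the benzyl ether or the ketal, or incomplete reduction of the E-isomer). The fallback sets out from stilbene 21 and replaces catalytic hydrogenation by a metal-free transfer reduction with diimide F4, generated in the flask from 2-nitrobenzenesulfonyl hydrazide and Et3N in CH2Cl2 at rt (repeated charges). Diimide cannot cleave benzylic C–O bonds, and the medium stays basic for the acetals. The fallback comes back to the route at bibenzyl 22.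

**Further compounds**
F1 | step 14 | methylenetriphenylphosphorane | C=P(c1ccccc1)(c1ccccc1)c1ccccc1
F2 | step 14 | 6-(2-{3-[2-(benzyloxy)-5-ethenylphenoxy]phenyl}ethyl)-4-(4-ethenylphenoxy)-2,2-diphenyl-1,3-benzodioxole (bis-styrene) | C(Cc1cc(Oc2ccc(C=C)cc2)c2OC(c3ccccc3)(c3ccccc3)Oc2c1)c1cccc(Oc2cc(C=C)ccc2OCc2ccccc2)c1
F3 | step 3 | methyl 3-[2-(benzyloxy)-5-(1,3-dioxolan-2-yl)phenoxy]benzoate | COC(=O)c1cccc(Oc2cc(C3OCCO3)ccc2OCc2ccccc2)c1
F4 | step 12 | diimide | N=N
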